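**Retrosynthetic overview**
- Feature: the all-trans oxygen triad at C2, C3 and C4 of the cyclohexene ring is C4, C3 and C2 of D-glucose. The carbocycle is the pyranose ring with O5 exchanged for C6, and glucose C5 becomes the quaternary C1.
- Target 20 ⇐ silyl ether 19 (C4–O desilylation) ⇐ spiro-epoxide 17 (C7–O benzoate by opening at the CH2) ⇐ dienol 16 (C1 set by epoxidation directed by the C2 hydroxyl).
- 16 ⇐ enone 14 (C1=C7 by methylenation, then PMB removal) ⇐ β-hydroxy ketone 12 (dehydration).
- 12 ⇐ enol ether 9 by Ferrier carbocyclization, which forms the C5–C6 bond and closes the only ring.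
- 9 ⇐ methyl α-D-glucopyranoside 1 through the 4,6-anisylidene acetal, 2-O-TBS, 3-O-Bz, reductive opening to the 4-O-PMB ether, 6-iodide and elimination.

Key step: step 7

Remark on the chemistry: carbocyclic compounds are numbered as in the target (C1 quaternary carbon, C7 exocyclic carbon). β denotes the ring face carrying the oxygens at C2 and C4, α the face carrying the C3 benzoate. The new carbinol of 12 is drawn as the epimer expected to predominate; its configuration is erased in step 8, so either epimer serves.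

Step 1
Reactants: 1 methyl α-D-glucopyranoside; 2 4-methoxybenzaldehyde dimethyl acetal
Product: 3 methyl 4,6-O-[(R)-4-methoxybenzylidene]-α-D-glucopyranoside
Conditions: camphorsulfonic acid (cat.), DMF, 50 °C, 200 mbar
Reagents that add atoms: 4-methoxybenzaldehyde dimethyl acetal (2), COC(OC)c1ccc(OC)cc1
Why: Acid-catalysed transacetalization should give the thermodynamically preferred trans-fused 1,3-dioxane across O4 and O6 with the aryl group equatorial, while removal of methanol drives the equilibrium.

Step 2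
Reactants: 3 methyl 4,6-O-[(R)-4-methoxybenzylidene]-α-D-glucopyranoside
Product: 4 methyl 2-O-(tert-butyldimethylsilyl)-4,6-O-[(R)-4-methoxybenzylidene]-α-D-glucopyranoside
Conditions: TBSCl, imidazole, DMF, 0 °C to rt
Reagents that add atoms: tert-butyldimethylsilyl chloride, CC(C)(C)[Si](C)(C)Cl
Why: Regioselective silylation should favour the 2-hydroxyl, which is the more acidic and more accessible of the two in 4,6-acetal-protected α-glucosides, the 3-hydroxyl being flanked by the acetal; any 3-O-silyl isomer would be removed by chromatography.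

Step 3
Reactants: 4 methyl 2-O-(tert-butyldimethylsilyl)-4,6-O-[(R)-4-methoxybenzylidene]-α-D-glucopyranoside; 5 benzoyl chloride
Product: 6 methyl 3-O-benzoyl-2-O-(tert-butyldimethylsilyl)-4,6-O-[(R)-4-methoxybenzylidene]-α-D-glucopyranoside
Conditions: BzCl, pyridine, DMAP (cat.), CH2Cl2, 0 °C to rt
Reagents that add atoms: benzoyl chloride (5), O=C(Cl)c1ccccc1
Why: DMAP-catalysed acylation of the only free hydroxyl should place the benzoate that the target carries at C3, under conditions that leave the silyl ether and the acetal untouched.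

Step 4
Reactants: 6 methyl 3-O-benzoyl-2-O-(tert-butyldimethylsilyl)-4,6-O-[(R)-4-methoxybenzylidene]-α-D-glucopyranoside
Product: 7 methyl 3-O-benzoyl-2-O-(tert-butyldimethylsilyl)-4-O-(4-methoxybenzyl)-α-D-glucopyranoside
Conditions: BH3·THF, Bu2BOTf, CH2Cl2, 0 °C; MeOH, then aq. NaHCO3
Reagents that add atoms: none
Why: In this regioselective reductive acetal opening the boron Lewis acid should bind the more accessible O6, so that the C–O6 bond breaks and hydride reduces the oxocarbenium ion on O4, leaving the PMB ether on O4 and the 6-hydroxyl free; borane at 0 °C should not reduce the benzoate, which rules out aluminium hydrides here.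

Step 5
Reactants: 7 methyl 3-O-benzoyl-2-O-(tert-butyldimethylsilyl)-4-O-(4-methoxybenzyl)-α-D-glucopyranoside
Product: 8 methyl 3-O-benzoyl-2-O-(tert-butyldimethylsilyl)-6-deoxy-6-iodo-4-O-(4-methoxybenzyl)-α-D-glucopyranoside
Conditions: I2, PPh3, imidazole, toluene, 70 °C
Reagents that add atoms: iodine, II
Why: Appel-type iodination of the single primary alcohol proceeds by SN2 displacement of the alkoxyphosphonium ion and should not touch the ester, silyl ether or PMB ether.

Step 6
Reactants: 8 methyl 3-O-benzoyl-2-O-(tert-butyldimethylsilyl)-6-deoxy-6-iodo-4-O-(4-methoxybenzyl)-α-D-glucopyranoside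
Product: 9 methyl 3-O-benzoyl-2-O-(tert-butyldimethylsilyl)-6-deoxy-4-O-(4-methoxybenzyl)-α-D-xylo-hex-5-enopyranoside
Conditions: DBU, THF, reflux
Reagents that add atoms: none
Why: E2 dehydroiodination can only use H5, the sole β-hydrogen, so the exocyclic enol ether should form, and the non-nucleophilic amidine base should spare the benzoate.

Step 7
Reactants: 9 methyl 3-O-benzoyl-2-O-(tert-butyldimethylsilyl)-6-deoxy-4-O-(4-methoxybenzyl)-α-D-xylo-hex-5-enopyranoside
Product: 12 3α-benzoyloxy-4β-(tert-butyldimethylsilyloxy)-5β-hydroxy-2β-(4-methoxybenzyloxy)cyclohexan-1-one, via hemiketal organomercurial 10 (not isolated), via mercurio keto-aldehyde 11 (not isolated)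
Conditions: Hg(OCOCF3)2 (5 mol%), acetone/H2O (2:1), rt
Reagents that add atoms: water, O
Why: In this Ferrier carbocyclization divalent mercury and water add across the electron-rich exocyclic enol ether to give hemiketal 10, which opens and loses methanol to the 6-mercurio 5-keto aldehyde 11; the mercury enolate at C6 then adds to the aldehyde and protonolysis returns the mercury salt, so a catalytic amount should suffice. The closest known reaction type is the mercury-salt-catalysed conversion of 6-deoxyhex-5-enopyranosides into 2-deoxyinosose derivatives, applied here to a substrate carrying silyl, benzoyl and PMB groups. The six-membered carbocycle closes by a 6-(enolexo)-exo-trig aldol that forms the C5–C6 bond of the target (glucose C1–C6). The one new stereocentre, the C5 carbinol, is governed by a chair-like transition state with the three ring oxygens equatorial, which should place the hydroxyl axial and trans to the C3 benzoate; either epimer is usable because step 8 removes this centre. The step needs chemoselective hydration of the enol ether with the C2 to C4 triad and its three protecting groups untouched, and no β-elimination of benzoate from the β-acyloxy ketone; the near-neutral aqueous acetone medium at room temperature and the regiospecific placement of the enolate at C6 by mercury should secure this.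

Step 8
Reactants: 12 3α-benzoyloxy-4β-(tert-butyldimethylsilyloxy)-5β-hydroxy-2β-(4-methoxybenzyloxy)cyclohexan-1-one
Product: 14 3α-benzoyloxy-4β-(tert-butyldimethylsilyloxy)-2β-(4-methoxybenzyloxy)cyclohex-5-en-1-one, via β-mesyloxy ketone 13 (not isolated)
Conditions: MsCl, Et3N, CH2Cl2, 0 °C
Reagents that add atoms: none
Why: Mesylation followed by E1cB elimination through the C6 enolate should give the enone, because the C6 methylene protons are more acidic and more accessible than H2 and mesylate is a far better leaving group than the C3 benzoate, so short exposure at 0 °C should avoid a second elimination.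

Step 9
Reactants: 14 3α-benzoyloxy-4β-(tert-butyldimethylsilyloxy)-2β-(4-methoxybenzyloxy)cyclohex-5-en-1-one
Product: 15 3α-benzoyloxy-4β-(tert-butyldimethylsilyloxy)-2β-(4-methoxybenzyloxy)-1-methylidenecyclohex-5-ene
Conditions: Tebbe reagent Cp2Ti(μ-CH2)(μ-Cl)AlMe2 (1.2 equiv), pyridine (cat.), THF/toluene, −40 to 0 °C
Reagents that add atoms: Tebbe reagent, C[Al-]1(C)C[Ti]([Cl+]1)(C2C=CC=C2)C2C=CC=C2
Why: Tebbe methylenation through a titanium methylidene and an oxatitanacyclobutane is non-basic, so the enolizable ketone with its β-benzoate should not eliminate, and ketones react faster than esters with this reagent, so a small excess at low temperature should spare the benzoate.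

Step 10
Reactants: 15 3α-benzoyloxy-4β-(tert-butyldimethylsilyloxy)-2β-(4-methoxybenzyloxy)-1-methylidenecyclohex-5-ene
Product: 16 3α-benzoyloxy-4β-(tert-butyldimethylsilyloxy)-1-methylidenecyclohex-5-en-2β-ol
Conditions: DDQ, CH2Cl2/pH 7 phosphate buffer (10:1), 0 °C
Reagents that add atoms: none
Why: Oxidative PMB cleavage by DDQ runs through hydride abstraction at the anisyl methylene and hydrolysis of the resulting oxocarbenium ion, and the diene, held s-trans by the ring, cannot undergo a Diels–Alder reaction with the quinone, so the C2 hydroxyl should be freed selectively.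

Step 11
Reactants: 16 3α-benzoyloxy-4β-(tert-butyldimethylsilyloxy)-1-methylidenecyclohex-5-en-2β-ol
Product: 17 spiro-epoxide 3α-benzoyloxy-4β-(tert-butyldimethylsilyloxy)-1β,7-epoxy-1-methylcyclohex-5-en-2β-ol (1-oxaspiro[2.5]oct-7-ene; epoxide oxygen on the β face of C1 and cis to the C2 hydroxyl; C7 on the α face)
Conditions: VO(acac)2 (5 mol%), t-BuOOH (decane), CH2Cl2, 0 °C to rt
Reagents that add atoms: tert-butyl hydroperoxide, CC(C)(C)OO
Why: In this hydroxyl-directed vanadium-catalysed epoxidation the vanadium alkoxide of the C2 hydroxyl should deliver the peroxide oxygen to the β face of the allylic C1=C7 alkene only, which sets the C1 stereocentre cis to O2 and leaves the C5=C6 alkene, which has no free allylic hydroxyl, untouched.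

Step 12
Reactants: 17 spiro-epoxide 3α-benzoyloxy-4β-(tert-butyldimethylsilyloxy)-1β,7-epoxy-1-methylcyclohex-5-en-2β-ol; 18 benzoic acid
Product: 19 1α-benzoyloxymethyl-3α-benzoyloxy-4β-(tert-butyldimethylsilyloxy)cyclohex-5-ene-1β,2β-diol
Conditions: Ti(OiPr)4 (1.5 equiv), PhCO2H, CH2Cl2, rt; aq. tartaric acid
Reagents that add atoms: benzoic acid (18), OC(=O)c1ccccc1
Why: In the Ti(OiPr)4-mediated opening of a 2,3-epoxy alcohol the titanium chelate of the C2 alkoxide and the epoxide oxygen should direct benzoate to the distal epoxide carbon, here the unhindered primary C7, by an SN2 path that leaves the C1–O bond and hence the C1 configuration intact.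

Step 13
Reactants: 19 1α-benzoyloxymethyl-3α-benzoyloxy-4β-(tert-butyldimethylsilyloxy)cyclohex-5-ene-1β,2β-diol
Product: 20 1α-benzoyloxymethyl-3α-benzoyloxycyclohex-5-ene-1β,2β,4β-triol (target)
Conditions: HF·pyridine, THF/pyridine, 0 °C to rt
Reagents that add atoms: none
Why: Fluoride-mediated desilylation under buffered, weakly acidic conditions should free the C4 hydroxyl without the benzoate migration that a basic fluoride source could cause among the neighbouring hydroxyls.

**Compound list**
1 | methyl α-D-glucopyranoside | OC[C@H]1O[C@H](OC)[C@H](O)[C@@H](O)[C@@H]1O | starting material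
2 | 4-methoxybenzaldehyde dimethyl acetal | COC(OC)c1ccc(OC)cc1 | starting material
3 | methyl 4,6-O-[(R)-4-methoxybenzylidene]-α-D-glucopyranoside | COc1ccc(cc1)[C@@H]1OC[C@H]2O[C@H](OC)[C@H](O)[C@@H](O)[C@@H]2O1 | intermediate
4 | methyl 2-O-(tert-butyldimethylsilyl)-4,6-O-[(R)-4-methoxybenzylidene]-α-D-glucopyranoside | COc1ccc(cc1)[C@@H]1OC[C@H]2O[C@H](OC)[C@H](O[Si](C)(C)C(C)(C)C)[C@@H](O)[C@@H]2O1 | intermediate
5 | benzoyl chloride | O=C(Cl)c1ccccc1 | starting material
6 | methyl 3-O-benzoyl-2-O-(tert-butyldimethylsilyl)-4,6-O-[(R)-4-methoxybenzylidene]-α-D-glucopyranoside | COc1ccc(cc1)[C@@H]1OC[C@H]2O[C@H](OC)[C@H](O[Si](C)(C)C(C)(C)C)[C@@H](OC(=O)c3ccccc3)[C@@H]2O1 | intermediate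
7 | methyl 3-O-benzoyl-2-O-(tert-butyldimethylsilyl)-4-O-(4-methoxybenzyl)-α-D-glucopyranoside | OC[C@H]1O[C@H](OC)[C@H](O[Si](C)(C)C(C)(C)C)[C@@H](OC(=O)c2ccccc2)[C@@H]1OCc1ccc(OC)cc1 | intermediate
8 | methyl 3-O-benzoyl-2-O-(tert-butyldimethylsilyl)-6-deoxy-6-iodo-4-O-(4-methoxybenzyl)-α-D-glucopyranoside | IC[C@H]1O[C@H](OC)[C@H](O[Si](C)(C)C(C)(C)C)[C@@H](OC(=O)c2ccccc2)[C@@H]1OCc1ccc(OC)cc1 | intermediate
9 | methyl 3-O-benzoyl-2-O-(tert-butyldimethylsilyl)-6-deoxy-4-O-(4-methoxybenzyl)-α-D-xylo-hex-5-enopyranoside | C=C1O[C@H](OC)[C@H](O[Si](C)(C)C(C)(C)C)[C@@H](OC(=O)c2ccccc2)[C@@H]1OCc1ccc(OC)cc1 | intermediate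
10 | hemiketal organomercurial: methyl 3-O-benzoyl-2-O-(tert-butyldimethylsilyl)-6-deoxy-5-hydroxy-4-O-(4-methoxybenzyl)-6-(trifluoroacetoxymercurio)-α-D-xylo-hexopyranoside (C5 configuration open) | OC1(C[Hg]OC(=O)C(F)(F)F)O[C@H](OC)[C@H](O[Si](C)(C)C(C)(C)C)[C@@H](OC(=O)c2ccccc2)[C@@H]1OCc1ccc(OC)cc1 | intermediate
11 | mercurio keto-aldehyde: 3-O-benzoyl-2-O-(tert-butyldimethylsilyl)-6-deoxy-4-O-(4-methoxybenzyl)-6-(trifluoroacetoxymercurio)-D-xylo-hexos-5-ulose | O=C[C@H](O[Si](C)(C)C(C)(C)C)[C@@H](OC(=O)c1ccccc1)[C@H](OCc1ccc(OC)cc1)C(=O)C[Hg]OC(=O)C(F)(F)F | intermediate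
12 | 3α-benzoyloxy-4β-(tert-butyldimethylsilyloxy)-5β-hydroxy-2β-(4-methoxybenzyloxy)cyclohexan-1-one | O=C1C[C@H](O)[C@H](O[Si](C)(C)C(C)(C)C)[C@@H](OC(=O)c2ccccc2)[C@@H]1OCc1ccc(OC)cc1 | intermediate
13 | β-mesyloxy ketone: 3α-benzoyloxy-4β-(tert-butyldimethylsilyloxy)-5β-(methanesulfonyloxy)-2β-(4-methoxybenzyloxy)cyclohexan-1-one | O=C1C[C@H](OS(C)(=O)=O)[C@H](O[Si](C)(C)C(C)(C)C)[C@@H](OC(=O)c2ccccc2)[C@@H]1OCc1ccc(OC)cc1 | intermediate
14 | 3α-benzoyloxy-4β-(tert-butyldimethylsilyloxy)-2β-(4-methoxybenzyloxy)cyclohex-5-en-1-one | O=C1C=C[C@H](O[Si](C)(C)C(C)(C)C)[C@@H](OC(=O)c2ccccc2)[C@@H]1OCc1ccc(OC)cc1 | intermediate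
15 | 3α-benzoyloxy-4β-(tert-butyldimethylsilyloxy)-2β-(4-methoxybenzyloxy)-1-methylidenecyclohex-5-ene | C=C1C=C[C@H](O[Si](C)(C)C(C)(C)C)[C@@H](OC(=O)c2ccccc2)[C@@H]1OCc1ccc(OC)cc1 | intermediate
16 | 3α-benzoyloxy-4β-(tert-butyldimethylsilyloxy)-1-methylidenecyclohex-5-en-2β-ol | C=C1C=C[C@H](O[Si](C)(C)C(C)(C)C)[C@@H](OC(=O)c2ccccc2)[C@@H]1O | intermediate
17 | spiro-epoxide 3α-benzoyloxy-4β-(tert-butyldimethylsilyloxy)-1β,7-epoxy-1-methylcyclohex-5-en-2β-ol (epoxide oxygen cis to the C2 hydroxyl) | C1O[C@@]12C=C[C@H](O[Si](C)(C)C(C)(C)C)[C@@H](OC(=O)c3ccccc3)[C@@H]2O | intermediate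
18 | benzoic acid | OC(=O)c1ccccc1 | starting material
19 | 1α-benzoyloxymethyl-3α-benzoyloxy-4β-(tert-butyldimethylsilyloxy)cyclohex-5-ene-1β,2β-diol | O=C(OC[C@@]1(O)C=C[C@H](O[Si](C)(C)C(C)(C)C)[C@@H](OC(=O)c2ccccc2)[C@@H]1O)c1ccccc1 | intermediate
20 | 1α-benzoyloxymethyl-3α-benzoyloxycyclohex-5-ene-1β,2β,4β-triol | O=C(OC[C@@]1(O)C=C[C@H](O)[C@@H](OC(=O)c2ccccc2)[C@@H]1O)c1ccccc1 | target

**Totals**
Total step count: 13. Longest linear sequence: 13 steps (1 to 20).

**Steps most likely to fail**

Step 12. Benzoate may enter at the tertiary allylic C1 or in a conjugate manner at C5 in place of C7, and the titanium alkoxides may shuttle benzoyl groups among O7, O2 and O3. The fallback sets out from dienol 16 and avoids the epoxide altogether. Hydrogen-bond-directed dihydroxylation with OsO4/TMEDA (1 equiv each, CH2Cl2, −78 °C; osmate ester cleaved with aq. NaHSO3) should add both oxygens to the exocyclic alkene from the face of the C2 hydroxyl. This would give 3α-benzoyloxy-4β-(tert-butyldimethylsilyloxy)-1α-(hydroxymethyl)cyclohex-5-ene-1β,2β-diol F1. Selective acylation of its primary hydroxyl (benzoyl chloride 5, 2,4,6-collidine, CH2Cl2, −40 °C) should then give 19, where the route is rejoined; steps 11 and 12 are bypassed.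

Step 9. Loss of the C3 benzoate by E1cB through the C2 enolate with subsequent aromatization, or methylenation of the benzoate carbonyl, may compete with methylenation of the ketone. The fallback sets out from enone 14 and uses a two-stage Peterson olefination. Addition of Me3SiCH2MgCl in the presence of CeCl3 (THF, −78 °C), a weakly basic reagent that adds 1,2 to enones, should give 3α-benzoyloxy-4β-(tert-butyldimethylsilyloxy)-2β-(4-methoxybenzyloxy)-1-[(trimethylsilyl)methyl]cyclohex-5-en-1-ol F2. Acid-promoted elimination (camphorsulfonic acid cat., CH2Cl2, 0 °C) should then give diene 15, where the route is rejoined.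

Step 7. Oxymercuration of the ester-deactivated, silyl-shielded enol ether may be slow, hydration may stop at the open keto aldehyde without aldol closure, or benzoate may be lost by β-elimination from the product. The fallback sets out from enol ether 9 and separates hydrolysis from ring closure. Dilute aqueous H2SO4 in acetone at rt should hydrolyse the enol ether, with loss of methanol, to 3-O-benzoyl-2-O-(tert-butyldimethylsilyl)-6-deoxy-4-O-(4-methoxybenzyl)-D-xylo-hexos-5-ulose F3. An amine-catalysed intramolecular aldol (L-proline, DMSO, rt) through the C6 enamine should then close the same C5–C6 bond in the same 6-(enolexo)-exo-trig mode and give β-hydroxy ketone 12, where the route is rejoined.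

**Further compounds**
F1 | step 12 | 3α-benzoyloxy-4β-(tert-butyldimethylsilyloxy)-1α-(hydroxymethyl)cyclohex-5-ene-1β,2β-diol | OC[C@@]1(O)C=C[C@H](O[Si](C)(C)C(C)(C)C)[C@@H](OC(=O)c2ccccc2)[C@@H]1O
F2 | step 9 | 3α-benzoyloxy-4β-(tert-butyldimethylsilyloxy)-2β-(4-methoxybenzyloxy)-1-[(trimethylsilyl)methyl]cyclohex-5-en-1-ol (C1 configuration open) | C[Si](C)(C)CC1(O)C=C[C@H](O[Si](C)(C)C(C)(C)C)[C@@H](OC(=O)c2ccccc2)[C@@H]1OCc1ccc(OC)cc1
F3 | step 7 | 3-O-benzoyl-2-O-(tert-butyldimethylsilyl)-6-deoxy-4-O-(4-methoxybenzyl)-D-xylo-hexos-5-ulose | O=C[C@H](O[Si](C)(C)C(C)(C)C)[C@@H](OC(=O)c1ccccc1)[C@H](OCc1ccc(OC)cc1)C(C)=O
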